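What stayed roughly the same between Friday's run and Thursday's was the substrate lost per minute up to the last reading, not the percentage: the charge rose 2.21-fold, that loss 1.29-fold. A meeting was held on the two new flasks, elm and alder.

common to all: gas 6.3 mM (held)
- Friday's: substrate 0.034 M; run made earlier
- Thursday's: substrate 0.075 M; run made earlier
- elm: substrate 0.050 M; time 3.0 h
- alder: substrate 0.050 M; time 2.0 h

| run | time / min | bis adduct / % | substrate / % | single product / % | triple product / % |
|---|---|---|---|---|---|
| Friday's | 6.00 | 0.4 | 99.8 | 0.3 | 0.6 |
| Friday's | 20.0 | 0 | 97.8 | 1.5 | 0 |
| Friday's | 30.0 | 0 | 96.2 | 4.3 | 0.4 |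
| Friday's | 50.0 | 0.4 | 92.2 | 7.6 | 0.5 |
| Friday's | 80.0 | 1.6 | 86.3 | 11.9 | 0.5 |
| Thursday's | 6.00 | 0.1 | 99.7 | 1.1 | 0 |
| Thursday's | 10.0 | 0 | 99.0 | 0.4 | 0.5 |
| Thursday's | 20.0 | 0 | 97.7 | 1.3 | 0 |
| Thursday's | 40.0 | 0 | 95.7 | 3.9 | 0 |
| Thursday's | 80.0 | 0 | 92.0 | 8.0 | 0.9 |

(standard deviation of a reading: 0.5 percentage points)

- at the start none of the gas is in solution
- a reading or a percentage of bis adduct counts all its forms, free or not
- a reading of substrate is of its free form alone

1. which of these there is most of at the end, counted by the substrate in it, elm (substrate / bis adduct / triple product / single product)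
2. which of these there is most of at the end, counted by the substrate in it, alder (substrate / bis adduct / triple product / single product)
3. how much there is at the end of the one of these that leads, in percent of the substrate charged: elm
4. how much there is at the end of the one of these that leads, in percent of the substrate charged: alder

The chair read the last points: Friday's run lost 0.0582 mM min⁻¹ on average, Thursday's 0.0750 mM min⁻¹. The secretary objected that these differ, since one reading's scatter is worth 0.00469 mM min⁻¹ on Thursday's figure. The chair answered that a loss so little moved by the charge may still be carried as a mean. It was agreed to call that mean the drain d, the substrate lost per minute at this gas level, 0.0666 mM min⁻¹.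

The secretary then reckoned the correction and not the remainder: with time t and charge c, the share left was taken as one minus d·t/c. That gives 76.0% for elm and 84.0% for alder. On this reckoning substrate leads in both, since the lost share in elm, 24.0%, is less than what remains, and alder runs for a shorter time.

The forecast, calling the reaction “close to zero order in substrate”, named substrate for elm and substrate for alder. It gave 76.5% (72% to 80%) and 84.5% (81.5% to 87.5%), slightly above the secretary's figures.

The flasks give substrate at 74.1% in elm and substrate at 82.6% in alder, inside the forecast's ranges.

    substrate + partner → single product (k = 88.0 L mol⁻¹ h⁻¹)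
    partner + single product → bis adduct (k = 150 L mol⁻¹ h⁻¹)
    partner + bis adduct → triple product (k = 76.0 L mol⁻¹ h⁻¹)
    substrate + bis adduct ⇌ idle adduct, settled at all times (K = 17.0 L mol⁻¹)
    gas ⇌ partner, rate k5*(csat - [partner]) (kL = 1.00 h⁻¹)

Elm lost 0.0719 mM min⁻¹ on average over its run, a little above d. Substrate keeps its lead in elm because the uptake of gas as partner, the rate-limiting step, is slow and the run is short; each is a part of the reason. With that slowness taken away, elm keeps 18.6% substrate and the lead turns; with the slowness left in place and the reading put off to ten times the time, elm keeps 2.28%.

Alder read at 8.0 h is the second case: d gives 36.1% substrate left. The computed flask holds 42.6%, and substrate's loss there is no small correction.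

(The earlier runs and the new flask are calculated on assumed constants; the scatter is artificial.)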